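Slowness was my first question: the electrophile is lost to the nucleophile (rate constant 7.0 × 10⁻⁴ /M/s) and to the protic impurity (0.0020 /M/s), and both partners thin out as they work.

all flasks: electrophile 0.069 M; nucleophile 0.0828 M; protic impurity 0.0690 M; time 5.0 h

| charge | free base |
|---|---|
| birch | 0.0690 M |
| cedar | 0.140 M |
| oak | 0.280 M |

- part of the electrophile that has reacted at the end, birch
- part of the electrophile that has reacted at the end, cedar
- part of the electrophile that has reacted at the end, oak
- what raising the concentration of free base from its lowest to its highest value here does to the part of the electrophile that has reacted (changes below 5 percentage points count as none) (no change / it rises / it falls)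

- percentages count the electrophile that a species holds: one idle adduct counts as two
- target is meant together with its idle adduct
- in an amount of target, one idle adduct counts as one target
- what has gone from electrophile into another species counts as reacted, even if it can come back
- run time (birch): 5.0 h

    electrophile + nucleophile → acid set free + target (k1 = 7.0 × 10⁻⁴ /M/s)
    nucleophile + acid set free ⇌ protonated nucleophile, settled at all times (K2 = 39000 /M)
    acid set free + free base ⇌ salt of the base, settled at all times (K3 = 3.8 × 10⁵ /M)
    electrophile + protic impurity → quenched substrate (k4 = 0.0020 /M/s)
    target ⇌ isomer of the product (K5 = 1.9, k5 = 5.0 × 10⁻⁵ /s)
    electrophile + target ⇌ idle adduct, settled at all times (K6 = 280 /M)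

At the charged levels the two together take the electrophile at 0.705 /h, a half-life of 0.983 h, and the impurity's drain is larger than the nucleophile's by a factor of 2.38. That slope flattens as the partners thin. Both meet the same free electrophile, so, with protonated nucleophile counted as nucleophile, the share of nucleophile left comes close to the share of impurity left raised to the ratio of the two rate constants, the selectivity factor 0.350.

With that rule I wrote the balance of the electrophile for birch: what the impurity and the nucleophile have taken together must reach the electrophile charged. It closes with the impurity at 35.4 % of its charge. That is the level I drew the impurity's curve running into, and the impurity's drain there is still larger, by a factor of 1.21, so I drew no crossing. The mean of the starting and closing drains is 0.513 /h, which over 5.0 h gives 92.3 % reacted. This is rough, since I left the idle adduct out of the clock, although in birch the equilibrium constant of its formation times the charged electrophile is 19.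

Birch has less free base than cedar or oak, yet the nucleophile's share of the bound acid there, reckoned at the charged levels, is 11.0 %, which ties up about 3.35 % of the nucleophile's charge at the closing level. So I expected 92.3 % in all three flasks and no change.

The forecast gave 91.5 %, 91.9 % and 92 %, no change, in its words “the nucleophile stays nearly all free and the base level barely matters”.

The simulation gave 91.7 %, 91.8 % and 91.8 %: no change, with a shift of 0.087 percentage points.

Birch still held 49 % of its impurity at 5.00 h, and the selectivity factor turns that into 26.7 % of the charged electrophile made into product. The flask held 23.0 % as target in all its forms and 3.37 % as isomer. In the neighbour of cedar charged with 0.28 M of electrophile, the impurity fell to 0.96 %, for which the same factor gives 23.8 %. That flask held 22.9 % as target and 0.407 % as isomer.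

The numbers of this flask stand for no real mixture.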